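Assumption: atoms are referred to by cembrane numbering of the target (C1 bears the acrylic acid; C3 secondary carbinol; C4–O–C7 tetrahydrofuran; C8=C19 exo-methylene; C11 acetoxy; C12 tertiary carbinol), and the SMILES is read as 1R,3R,4R,7S,11S,12R.

## Retrosynthetic overview

1. Target ⇐ macrocyclic C11-hydroxy-C12-ketone: C12 by chelate-controlled MeMgBr addition, then acetylation and C17 oxidation.
2. 14-membered ring (formed second) ⇐ C9–C10 bond by Ni-electrocatalytic decarboxylative allyl–alkyl macrocyclization of a seco redox-active ester.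
3. Seco acid ⇐ C12–C13 Weinreb ketone synthesis between a west alkyllithium and an (S)-malic acid-derived Weinreb amide (source of C11).
4. West fragment ⇐ cis-THF (formed first) by Os-catalysed oxidative cyclization of a 3,4-diol; C4 by chelate-controlled Grignard addition to a methyl ketone.
5. Methyl ketone ⇐ ring ozonolysis of a cis-carveol derivative from (R)-carvone (source of C1; C3 by Luche reduction).

## Route

Step 1
Reactants: 1, (R)-(−)-carvone
Product: 2, (5R)-5-(3-chloroprop-1-en-2-yl)-2-methylcyclohex-2-en-1-one (10-chlorocarvone)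
Conditions: Ca(OCl)2, CO2 (dry ice), CH2Cl2/H2O, 0 °C
Reagents that add atoms: calcium hypochlorite, [Ca+2].[O-]Cl.[O-]Cl
Why: HOCl ene-type allylic chlorination attacks only the electron-rich isopropenyl group (the enone C=C is inert) and leaves the stereocentre untouched.

Step 2
Reactants: 2
Product: 3, 2-[(1R)-4-methyl-5-oxocyclohex-3-en-1-yl]prop-2-en-1-yl acetate
Conditions: KOAc, Bu4NI (cat.), DMF, 60 °C
Reagents that add atoms: potassium acetate, CC(=O)[O-].[K+]
Why: SN2 displacement of a primary allylic chloride by acetate.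

Step 3
Reactants: 3
Product: 4, (1R,5R)-5-(3-hydroxyprop-1-en-2-yl)-2-methylcyclohex-2-en-1-ol (cis)
Conditions: NaBH4, CeCl3·7H2O, MeOH, −20 °C; then K2CO3, rt
Reagents that add atoms: none
Why: Luche 1,2-reduction of the carvone enone gives the cis-carveol-type alcohol (pseudo-equatorial OH cis to the C5 substituent, sets C3), and methanolysis removes the acetate in the same pot.

Step 4
Reactants: 4
Product: 5, (1R,5R)-5-{3-[(tert-butyldiphenylsilyl)oxy]prop-1-en-2-yl}-2-methylcyclohex-2-en-1-ol
Conditions: TBDPSCl (1.05 equiv), imidazole, CH2Cl2, 0 °C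
Reagents that add atoms: tert-butyl(chloro)diphenylsilane, CC(C)(C)[Si](Cl)(c1ccccc1)c1ccccc1
Why: selective silylation of the primary over the secondary allylic alcohol.

Step 5
Reactants: 5
Product: 6, 1-[(2R,4S)-4-{3-[(tert-butyldiphenylsilyl)oxy]prop-1-en-2-yl}-6-methoxyoxan-2-yl]ethan-1-one (anomeric mixture; C4 methyl ketone, C13 as cyclic methyl acetal on O3)
Conditions: O3, CH2Cl2/MeOH, −78 °C (Sudan Red 7B end point); Me2S; then CSA (cat.), MeOH, 0 °C
Reagents that add atoms: ozone, [O-][O+]=O; methanol, CO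
Why: ozonolysis cleaves the trisubstituted ring alkene in preference to the 1,1-disubstituted alkene (deactivated and shielded by the allylic OTBDPS), the C3–OH traps the aldehyde as a lactol, and Fischer glycosidation gives the acetal.

Step 6
Reactants: 6; 7, 5-bromo-2-methylpent-2-ene (as its Grignard reagent)
Product: 8, (2R)-2-[(2R,4S)-4-{3-[(tert-butyldiphenylsilyl)oxy]prop-1-en-2-yl}-6-methoxyoxan-2-yl]-6-methylhept-5-en-2-ol
Conditions: 7, Mg, THF; then 6, THF, −78 °C
Reagents that add atoms: 7 (via Grignard), CC(C)=CCCBr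
Why: Cram-chelate Grignard addition: Mg bridges the ring oxygen on C3 and the ketone, so the nucleophile enters from the C3–H face (anti to ring C2) and gives 4R.

Step 7
Reactants: 8
Product: 9, (3R,5R,6R)-3-{3-[(tert-butyldiphenylsilyl)oxy]prop-1-en-2-yl}-6,10-dimethylundec-9-ene-1,5,6-triol
Conditions: AcOH/THF/H2O, 45 °C; then NaBH4, MeOH, 0 °C
Reagents that add atoms: water, O
Why: mild hydrolysis of the 2-deoxy-glycoside-type acetal to the lactol, then borohydride reduction of the open-chain aldehyde; this frees the 3,4-diol.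

Step 8
Reactants: 9
Product: 10, (1R,3R)-3-{3-[(tert-butyldiphenylsilyl)oxy]prop-1-en-2-yl}-1-[(2R,5S)-5-(2-hydroxypropan-2-yl)-2-methyloxolan-2-yl]pentane-1,5-diol
Conditions: K2OsO2(OH)4 (5 mol %), pyridine N-oxide, citric acid, Cu(OTf)2 (cat.), MeCN/aq. buffer, 60 °C
Reagents that add atoms: pyridine N-oxide (terminal O source), [O-][n+]1ccccc1
Why: Donohoe Os(VI) oxidative cyclization: the osmate ester chelated by the 3,4-diol adds syn across C7=C8, so O4–C7 forms on the face carrying C3 and gives only the 2,5-cis THF (7S); without free OsO4 the remote 1,1-disubstituted alkene is not dihydroxylated.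

Step 9
Reactants: 10
Product: 11, the C13 primary iodide of 10 (C3–OH and C8–OH free)
Conditions: I2, PPh3, imidazole, CH2Cl2, 0 °C
Reagents that add atoms: iodine, II
Why: Appel-type iodination is selective for the only primary alcohol.

Step 10
Reactants: 11
Product: 12, the C3 triethylsilyl ether of 11
Conditions: TESCl, imidazole, DMAP (cat.), CH2Cl2, rt
Reagents that add atoms: chlorotriethylsilane, CC[Si](Cl)(CC)CC
Why: the secondary alcohol is silylated while the tertiary C8–OH does not react.

Step 11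
Reactants: 12
Product: 13, the C7 isopropenyl compound (C8(=CH2)CH3 on the THF; C13–I, C3–OTES, C17–OTBDPS)
Conditions: Martin sulfurane, CH2Cl2, 0 °C to rt
Reagents that add atoms: none
Why: dehydration of the tertiary alcohol proceeds towards a methyl group (six equivalent β-H; loss of the α-oxy C7–H to an enol ether is disfavoured) and tolerates the primary iodide.

Step 12
Reactants: 14, (S)-2-(2,2-dimethyl-5-oxo-1,3-dioxolan-4-yl)acetic acid (L-malic acid acetonide)
Product: 15, (S)-3-hydroxy-4-[methoxy(methyl)amino]-4-oxobutanoic acid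
Conditions: MeNH(OMe)·HCl, i-PrMgCl, THF, −20 to 0 °C
Reagents that add atoms: N,O-dimethylhydroxylamine, CNOC
Why: aminolysis of the activated dioxolanone carbonyl gives the Weinreb amide of the α-hydroxy carboxyl with loss of acetone, without touching C11.

Step 13
Reactants: 13; 15
Product: 16, seco α-hydroxy ketone acid (HO2C–C10H2–C11H(OH)–C12(=O)–C13H2–; C8 isopropenyl, C3–OTES, C17–OTBDPS)
Conditions: 13, t-BuLi (2.1 equiv), Et2O, −78 °C; add to 15 (2 equiv, pre-treated with LiHMDS, 4 equiv, THF), −78 to −10 °C; aq. citric acid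
Reagents that add atoms: none other than 15
Why: iodine–lithium exchange followed by Weinreb ketone synthesis; the chelated tetrahedral intermediate prevents over-addition, and the carboxylate and alkoxide of 15 are spectators.

Step 14
Reactants: 16
Product: 17, the C9 allylic chloride of 16 (C7–C(=CH2)CH2Cl)
Conditions: Ca(OCl)2, CO2 (dry ice), CH2Cl2/H2O, 0 °C, 20 min
Reagents that add atoms: calcium hypochlorite, [Ca+2].[O-]Cl.[O-]Cl
Why: ene-type chlorination occurs at the only alkene that carries an allylic CH3; the C15 alkene has none and is deactivated by its allylic OSi group.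

Step 15
Reactants: 17
Product: 18, N-(acyloxy)phthalimide redox-active ester of 17
Conditions: N-hydroxyphthalimide, DIC, DMAP (cat.), CH2Cl2, 0 °C
Reagents that add atoms: N-hydroxyphthalimide, O=C1c2ccccc2C(=O)N1O
Why: Steglich-type esterification of the carboxylic acid; the hindered β-hydroxyl is not acylated.

Step 16
Reactants: 18
Product: 19, macrocyclic α-hydroxy ketone (14-membered carbocycle with cis-4,7-epoxide, C8 exo-methylene, C12 ketone, C11–OH, C3–OTES, C1–C(=CH2)CH2OTBDPS)
Conditions: NiBr2·glyme (20 mol %), 4,4′-di-tert-butyl-2,2′-bipyridine, LiBr, DMA, Zn anode/RVC cathode, constant current (3 mA, ca. 2.5 F/mol), syringe-pump addition to 2 mM, rt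
Reagents that add atoms: none
Why: Proposed new method: a Ni-electrocatalytic intramolecular decarboxylative allyl–alkyl coupling used as a macrocyclization, in which cathodically formed Ni(0) adds to the 2-substituted allylic chloride to give a π-allyl–Ni(II) with two equivalent CH2 termini (no regiochemical issue), low-valent Ni reduces the tethered ester to the primary C10 radical (loss of CO2 and phthalimide), and radical capture at Ni followed by C(sp3)–C(sp3) reductive elimination closes the ring with no stereocentre at risk; the closest known reactions are intermolecular Ni-electrocatalytic decarboxylative C(sp3)–C(sp3) couplings of redox-active esters and Ni-catalysed reductive allyl–alkyl cross-electrophile couplings.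

Step 17
Reactants: 19
Product: 20, macrocyclic 11,12-diol (C12 tertiary carbinol with C20 methyl)
Conditions: MeMgBr (5 equiv), THF, −78 °C
Reagents that add atoms: methylmagnesium bromide, C[Mg]Br
Why: Cram-chelate addition through the C11 magnesium alkoxide: methyl enters from the C11–H face (also the peripheral face of the ring, anti to C10) and gives 12R.

Step 18
Reactants: 20
Product: 21, C11 acetate of 20
Conditions: Ac2O, pyridine, DMAP (cat.), CH2Cl2, 0 °C
Reagents that add atoms: acetic anhydride, CC(=O)OC(C)=O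
Why: only the secondary C11–OH is acylated (C12–OH is tertiary, C3–OH is silylated).

Step 19
Reactants: 21
Product: 22, the C17 primary allylic alcohol (C3–OH and C12–OH free, C11–OAc)
Conditions: HF·pyridine, pyridine/THF, 0 °C to rt
Reagents that add atoms: none
Why: global desilylation (TES and TBDPS) under buffered conditions that leave the acetate alone.

Step 20
Reactants: 22
Product: 23, target
Conditions: TEMPO (cat.), PhI(OAc)2, CH2Cl2, rt; then NaClO2, NaH2PO4, 2-methyl-2-butene, t-BuOH/H2O
Reagents that add atoms: sodium chlorite, [O-]Cl=O.[Na+]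
Why: TEMPO/BAIB oxidizes only the primary allylic alcohol to the enal (the hindered secondary C3–OH is untouched), and Pinnick oxidation gives the acrylic acid.

## Compound list

1 | (R)-(−)-carvone | CC1=CC[C@H](CC1=O)C(C)=C | starting material
2 | (5R)-5-(3-chloroprop-1-en-2-yl)-2-methylcyclohex-2-en-1-one | CC1=CC[C@H](CC1=O)C(CCl)=C | intermediate
3 | 2-[(1R)-4-methyl-5-oxocyclohex-3-en-1-yl]prop-2-en-1-yl acetate | CC1=CC[C@H](CC1=O)C(COC(C)=O)=C | intermediate
4 | (1R,5R)-5-(3-hydroxyprop-1-en-2-yl)-2-methylcyclohex-2-en-1-ol | CC1=CC[C@H](C[C@H]1O)C(CO)=C | intermediate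
5 | (1R,5R)-5-{3-[(tert-butyldiphenylsilyl)oxy]prop-1-en-2-yl}-2-methylcyclohex-2-en-1-ol | CC1=CC[C@H](C[C@H]1O)C(CO[Si](c2ccccc2)(c3ccccc3)C(C)(C)C)=C | intermediate
6 | 1-[(2R,4S)-4-{3-[(tert-butyldiphenylsilyl)oxy]prop-1-en-2-yl}-6-methoxyoxan-2-yl]ethan-1-one (anomers) | CC(=O)[C@H]1C[C@@H](CC(OC)O1)C(=C)CO[Si](c2ccccc2)(c3ccccc3)C(C)(C)C | intermediate
7 | 5-bromo-2-methylpent-2-ene | CC(C)=CCCBr | starting material
8 | (2R)-2-[(2R,4S)-4-{3-[(tert-butyldiphenylsilyl)oxy]prop-1-en-2-yl}-6-methoxyoxan-2-yl]-6-methylhept-5-en-2-ol | CC(C)=CCC[C@@](C)(O)[C@H]1C[C@@H](CC(OC)O1)C(=C)CO[Si](c2ccccc2)(c3ccccc3)C(C)(C)C | intermediate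
9 | (3R,5R,6R)-3-{3-[(tert-butyldiphenylsilyl)oxy]prop-1-en-2-yl}-6,10-dimethylundec-9-ene-1,5,6-triol | CC(C)=CCC[C@@](C)(O)[C@H](O)C[C@@H](CCO)C(=C)CO[Si](c1ccccc1)(c2ccccc2)C(C)(C)C | intermediate
10 | (1R,3R)-3-{3-[(tert-butyldiphenylsilyl)oxy]prop-1-en-2-yl}-1-[(2R,5S)-5-(2-hydroxypropan-2-yl)-2-methyloxolan-2-yl]pentane-1,5-diol | CC(C)(O)[C@@H]1CC[C@@](C)(O1)[C@H](O)C[C@@H](CCO)C(=C)CO[Si](c2ccccc2)(c3ccccc3)C(C)(C)C | intermediate
11 | C13 iodide of 10 | CC(C)(O)[C@@H]1CC[C@@](C)(O1)[C@H](O)C[C@@H](CCI)C(=C)CO[Si](c2ccccc2)(c3ccccc3)C(C)(C)C | intermediate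
12 | C3–OTES ether of 11 | CC(C)(O)[C@@H]1CC[C@@](C)(O1)[C@H](O[Si](CC)(CC)CC)C[C@@H](CCI)C(=C)CO[Si](c2ccccc2)(c3ccccc3)C(C)(C)C | intermediate
13 | C7-isopropenyl iodide (dehydrated 12) | CC(=C)[C@@H]1CC[C@@](C)(O1)[C@H](O[Si](CC)(CC)CC)C[C@@H](CCI)C(=C)CO[Si](c2ccccc2)(c3ccccc3)C(C)(C)C | intermediate
14 | (S)-2-(2,2-dimethyl-5-oxo-1,3-dioxolan-4-yl)acetic acid | CC1(C)O[C@@H](CC(=O)O)C(=O)O1 | starting material
15 | (S)-3-hydroxy-4-[methoxy(methyl)amino]-4-oxobutanoic acid | OC(=O)C[C@H](O)C(=O)N(C)OC | intermediate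
16 | seco α-hydroxy ketone acid | OC(=O)C[C@H](O)C(=O)CC[C@H](C[C@@H](O[Si](CC)(CC)CC)[C@@]1(C)CC[C@H](O1)C(C)=C)C(=C)CO[Si](c2ccccc2)(c3ccccc3)C(C)(C)C | intermediate
17 | C9 allylic chloride of 16 | OC(=O)C[C@H](O)C(=O)CC[C@H](C[C@@H](O[Si](CC)(CC)CC)[C@@]1(C)CC[C@H](O1)C(CCl)=C)C(=C)CO[Si](c2ccccc2)(c3ccccc3)C(C)(C)C | intermediate
18 | N-(acyloxy)phthalimide ester of 17 | O=C(C[C@H](O)C(=O)CC[C@H](C[C@@H](O[Si](CC)(CC)CC)[C@@]1(C)CC[C@H](O1)C(CCl)=C)C(=C)CO[Si](c2ccccc2)(c3ccccc3)C(C)(C)C)ON4C(=O)c5ccccc5C4=O | intermediate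
19 | macrocyclic C11-hydroxy-C12-ketone (C3–OTES, C17–OTBDPS) | C=C(CO[Si](c1ccccc1)(c2ccccc2)C(C)(C)C)[C@@H]3CCC(=O)[C@@H](O)CCC(=C)[C@@H]4CC[C@@](C)(O4)[C@H](O[Si](CC)(CC)CC)C3 | intermediate
20 | macrocyclic 11,12-diol | C=C(CO[Si](c1ccccc1)(c2ccccc2)C(C)(C)C)[C@@H]3CC[C@@](C)(O)[C@@H](O)CCC(=C)[C@@H]4CC[C@@](C)(O4)[C@H](O[Si](CC)(CC)CC)C3 | intermediate
21 | C11 acetate of 20 | C=C(CO[Si](c1ccccc1)(c2ccccc2)C(C)(C)C)[C@@H]3CC[C@@](C)(O)[C@@H](OC(C)=O)CCC(=C)[C@@H]4CC[C@@](C)(O4)[C@H](O[Si](CC)(CC)CC)C3 | intermediate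
22 | C17 allylic alcohol (desilylated 21) | C=C(CO)[C@@H]1CC[C@@](C)(O)[C@@H](OC(C)=O)CCC(=C)[C@@H]2CC[C@@](C)(O2)[C@H](O)C1 | intermediate
23 | target | C=C(C(=O)O)[C@@H]1CC[C@@](C)(O)[C@@H](OC(C)=O)CCC(=C)[C@@H]2CC[C@@](C)(O2)[C@H](O)C1 | target

## Step count and risks

Total steps: 20. Longest linear sequence: 19 (steps 1–11 and 13–20 from carvone); step 12 is a one-step side branch from 14.

Steps most likely to fail:

- **Step 16 (proposed new macrocyclization).** Risks are reduction or dimerization of the C10 radical and oligomerization at the allyl terminus. Fallback with known chemistry: build the east end from the Weinreb amide of (S)-2,3-O-isopropylideneglyceric acid so that C10 is an aldehyde, close the ring by a Cr(II)-mediated intramolecular Nozaki–Hiyama allylation of the same allylic chloride, and remove the extra C10–OH by Barton–McCombie deoxygenation.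
- **Step 13 (alkyllithium addition to the unprotected hydroxy-acid Weinreb amide).** Risks are low conversion of the dianion and competing attack on the carboxylate. Fallback: replace carbanion addition by transition-metal acylation, either a Ni-catalysed reductive coupling of iodide 13 with an S-2-pyridyl thioester of O-silyl malic acid 4-tert-butyl ester, or a Pd-catalysed Fukuyama coupling of the derived alkylzinc.
- **Step 14 (late ene-chlorination next to an α-ketol and a second 1,1-disubstituted alkene).** Risks are oxidation of the ketol and chlorination at the C15 alkene. Fallback: SeO2/t-BuOOH allylic hydroxylation of the C8 isopropenyl methyl, then conversion of the allylic alcohol to its methyl carbonate as the π-allyl precursor for step 16.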